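**Retrosynthetic overview**

1. Each E ring (atoms E1–E6) is a phloroglucinol nucleus: E2, E4 and E6 carry free hydroxyls, E1 the oxygen bridge to ring D, E5 ring F and E3 hydrogen. E6–E1–E2 is therefore the carbon triad of an O-aryl malonate (both carboxyl carbons end as C–OH), and E3–E4–E5 is C2–C3–C4 of a 4-aryl-3-oxobutanoate.
2. Both E rings are cut at once at E2–E3 and E5–E6, giving a ring D bis(aryloxymalonate) and two molecules of ethyl 3-oxo-4-(2,4,6-trimethoxyphenyl)butanoate. The ester left on E3 is then lost as CO2 and all sixteen methyl ethers are cleaved.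
3. Ring D enters the annulation already carrying the finished ring C–B(B')–A chain on its O1, so no bond has to be made at that flanked oxygen once the E rings exist. D–O–C and C–O–B come from Ullmann couplings in which the phenol is always the 2,6-dioxygenated partner, A–O–B from a Chan–Lam coupling, and B–B' from a Suzuki coupling.
4. The keto ester comes from 2,4,6-trimethoxybenzaldehyde by one-carbon homologation and a Roskamp reaction.
5. Rings A, B, B', C, D and F are bought as arenes and joined in the order D–C, then B (with A), then B'. The two E rings are the only rings formed, both in step 16.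

Key step: step 16

Remark on the chemistry: ethyl esters are used on both annulation partners so that the ethoxide set free cannot scramble ester groups. No compound of the route has a stereocentre that must be controlled. In names, ArABC = 4-[4-(3,5-dimethoxyphenoxy)-3,5-dimethoxy-2-(2,4,6-trimethoxyphenyl)phenoxy]-3,5-dimethoxyphenyl (ring C carrying rings B, B' and A, attached through C4 of ring C).

**Route**

Step 1
Reactants: 1 1-(2,6-dihydroxy-4-methoxyphenyl)ethan-1-one
Product: 2 1-[2,6-bis(benzyloxy)-4-methoxyphenyl]ethan-1-one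
Conditions: BnBr (2.5 equiv), K2CO3, DMF, 70 °C
Reagents that add atoms: benzyl bromide, BrCc1ccccc1
Why: Williamson O-benzylation of both chelated phenols (hence DMF and heat) gives ethers that survive the peracid, copper and palladium steps and leave later by hydrogenolysis.

Step 2
Reactants: 2 1-[2,6-bis(benzyloxy)-4-methoxyphenyl]ethan-1-one
Product: 4 2,6-bis(benzyloxy)-4-methoxyphenol, via aryl acetate 3 (not isolated)
Conditions: mCPBA, CH2Cl2, 0 °C to rt; then K2CO3 (cat.), MeOH, rt, argon
Reagents that add atoms: meta-chloroperoxybenzoic acid, OOC(=O)c1cccc(Cl)c1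
Why: Baeyer–Villiger oxidation in which the electron-rich aryl group migrates in preference to methyl, followed by methanolysis of the aryl acetate, should give the phenol whose oxygen becomes D1–O.

Step 3
Reactants: 5 4-bromo-2,6-dimethoxyphenol
Product: 6 5-bromo-1,3-dimethoxy-2-(methoxymethoxy)benzene
Conditions: NaH, DMF, 0 °C; MOMCl, 0 °C to rt
Reagents that add atoms: chloromethyl methyl ether, COCCl
Why: Williamson-type protection as the methoxymethyl acetal masks O1 of ring C, so that in step 4 only phenol 4 can be arylated.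

Step 4
Reactants: 4 2,6-bis(benzyloxy)-4-methoxyphenol; 6 5-bromo-1,3-dimethoxy-2-(methoxymethoxy)benzene
Product: 7 1,3-bis(benzyloxy)-2-[3,5-dimethoxy-4-(methoxymethoxy)phenoxy]-5-methoxybenzene
Conditions: CuI (20 mol%), N,N-dimethylglycine hydrochloride (60 mol%), Cs2CO3, 1,4-dioxane, 100 °C, argon
Reagents that add atoms: none
Why: Ullmann diaryl ether synthesis between a 2,6-dialkoxyphenol, an established nucleophile class, and a bromide without ortho substituents should form the D1–O–C4 ether.

Step 5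
Reactants: 7 1,3-bis(benzyloxy)-2-[3,5-dimethoxy-4-(methoxymethoxy)phenoxy]-5-methoxybenzene
Product: 8 4-[2,6-bis(benzyloxy)-4-methoxyphenoxy]-2,6-dimethoxyphenol
Conditions: HCl (cat.), MeOH/THF, 50 °C
Reagents that add atoms: none
Why: Acid-catalysed acetal cleavage (transacetalisation to dimethoxymethane) frees the ring C phenol while benzyl, methyl and diaryl ethers stay intact.

Step 6
Reactants: 9 2,6-dimethoxyphenol
Product: 10 4-iodo-2,6-dimethoxyphenol
Conditions: NIS (1.0 equiv), MeCN, 0 °C, dark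
Reagents that add atoms: N-iodosuccinimide, O=C1CCC(=O)N1I
Why: Electrophilic aromatic iodination goes para to the free hydroxyl, the only open position that it activates.

Step 7
Reactants: 10 4-iodo-2,6-dimethoxyphenol
Product: 11 4-iodo-2,6-dimethoxyphenyl acetate
Conditions: Ac2O, pyridine, DMAP (cat.), CH2Cl2, rt
Reagents that add atoms: acetic anhydride, CC(=O)OC(C)=O
Why: Acetylation damps the phenol so that the next halogenation is directed by the two methoxy groups and ipso attack at the iodine-bearing carbon is avoided.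

Step 8
Reactants: 11 4-iodo-2,6-dimethoxyphenyl acetate
Product: 13 3-bromo-4-iodo-2,6-dimethoxyphenol, via bromo iodo acetate 12 (not isolated)
Conditions: NBS (1.0 equiv), MeCN, rt; then K2CO3 (cat.), MeOH, rt
Reagents that add atoms: N-bromosuccinimide, O=C1CCC(=O)N1Br
Why: Electrophilic bromination goes ortho to one methoxy group and para to the other (C3 and C5 are equivalent, so one product can form), and mild methanolysis then returns the phenol.

Step 9
Reactants: 13 3-bromo-4-iodo-2,6-dimethoxyphenol; 14 (3,5-dimethoxyphenyl)boronic acid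
Product: 15 2-bromo-4-(3,5-dimethoxyphenoxy)-1-iodo-3,5-dimethoxybenzene
Conditions: Cu(OAc)2 (2 equiv), pyridine, 4 Å molecular sieves, CH2Cl2, air, rt
Reagents that add atoms: none
Why: Chan–Lam O-arylation runs at room temperature on di-ortho-substituted phenols and leaves the aryl iodide and bromide untouched, which a thermal Ullmann coupling would not.

Step 10
Reactants: 8 4-[2,6-bis(benzyloxy)-4-methoxyphenoxy]-2,6-dimethoxyphenol; 15 2-bromo-4-(3,5-dimethoxyphenoxy)-1-iodo-3,5-dimethoxybenzene
Product: 16 1,3-bis(benzyloxy)-2-{4-[2-bromo-4-(3,5-dimethoxyphenoxy)-3,5-dimethoxyphenoxy]-3,5-dimethoxyphenoxy}-5-methoxybenzene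
Conditions: CuI (20 mol%), N,N-dimethylglycine hydrochloride (60 mol%), Cs2CO3, 1,4-dioxane, 90 °C, argon
Reagents that add atoms: none
Why: Ullmann etherification that is chemoselective for the iodide (one small ortho neighbour) over the doubly flanked bromide should form the C1–O–B4 ether.

Step 11
Reactants: 16 1,3-bis(benzyloxy)-2-{4-[2-bromo-4-(3,5-dimethoxyphenoxy)-3,5-dimethoxyphenoxy]-3,5-dimethoxyphenoxy}-5-methoxybenzene; 17 (2,4,6-trimethoxyphenyl)boronic acid
Product: 18 1,3-bis(benzyloxy)-5-methoxy-2-(ArABC-oxy)benzene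
Conditions: Pd(OAc)2 (10 mol%), SPhos (20 mol%), K3PO4, toluene/H2O, 100 °C; 17 (3 equiv) in portions
Reagents that add atoms: none
Why: Suzuki–Miyaura coupling with a bulky dialkylbiarylphosphine is the established way to tetra-ortho-substituted biaryls, and the protodeboronation-prone boronic acid is used in excess.

Step 12
Reactants: 18 1,3-bis(benzyloxy)-5-methoxy-2-(ArABC-oxy)benzene
Product: 19 5-methoxy-2-(ArABC-oxy)benzene-1,3-diol
Conditions: H2 (1 atm), Pd/C (10%), THF/MeOH, rt
Reagents that add atoms: none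
Why: Catalytic hydrogenolysis removes both benzyl ethers, and no halide or other reducible group remains.

Step 13
Reactants: 19 5-methoxy-2-(ArABC-oxy)benzene-1,3-diol; 20 diethyl bromomalonate
Product: 21 tetraethyl 2,2'-{[5-methoxy-2-(ArABC-oxy)-1,3-phenylene]bis(oxy)}dimalonate
Conditions: 20 (2.4 equiv), K2CO3, acetone, rt, argon
Reagents that add atoms: none
Why: SN2 O-alkylation of the two phenoxides by the bromomalonate under mild carbonate conditions gives the bis(aryloxymalonate), so the D–O–E1 bonds are made at sp3 carbon.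

Step 14
Reactants: 22 2,4,6-trimethoxybenzaldehyde; 23 (methoxymethyl)triphenylphosphonium chloride
Product: 25 2-(2,4,6-trimethoxyphenyl)acetaldehyde, via enol ether 24 (not isolated)
Conditions: 23, KOtBu, THF, 0 °C; 22, 0 °C to rt; then 2 M HCl, THF, rt
Reagents that add atoms: water, O
Why: Wittig methoxymethylenation followed by hydrolysis of the enol ether is a standard one-carbon homologation of an aromatic aldehyde, and both enol ether isomers give the same aldehyde.

Step 15
Reactants: 25 2-(2,4,6-trimethoxyphenyl)acetaldehyde; 26 ethyl diazoacetate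
Product: 27 ethyl 3-oxo-4-(2,4,6-trimethoxyphenyl)butanoate
Conditions: SnCl2 (10 mol%), CH2Cl2, rt
Reagents that add atoms: none
Why: Roskamp reaction (Lewis acid-promoted addition of the diazo ester to the aldehyde, 1,2-hydride shift, loss of N2) gives the β-keto ester directly.

Step 16
Reactants: 21 tetraethyl 2,2'-{[5-methoxy-2-(ArABC-oxy)-1,3-phenylene]bis(oxy)}dimalonate; 27 ethyl 3-oxo-4-(2,4,6-trimethoxyphenyl)butanoate (2.3 equiv)
Product: 29 diethyl 3,3'-{[5-methoxy-2-(ArABC-oxy)-1,3-phenylene]bis(oxy)}bis[2,4,6-trihydroxy-5-(2,4,6-trimethoxyphenyl)benzoate], via acyclic bis(Claisen adduct) 28 (not isolated)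
Conditions: 27, NaH (2.3 equiv), THF, 0 °C; 21, 65 °C; then NaH (5 equiv), EtOH (cat.), toluene, 100 °C; 1 M HCl
Reagents that add atoms: none
Why: Proposed new method: the sodium enolate of 27 should be C-acylated at its C2 by one ester of each still un-ionised aryloxymalonate (intermolecular Claisen condensation, ethoxide lost, adduct 28 held as its tricarbonyl enolate); the second charge of NaH, with ethoxide as proton shuttle, then reaches the benzylic C4 as the dienolate, which attacks the remaining malonate ester, and loss of ethoxide gives a cyclohexane-1,3,5-trione that tautomerises to the aromatic triol, so that E2–E3 and E5–E6 are formed in each half. The closest known reaction types are the alkoxide-mediated condensation of malonic esters with 3-oxoglutarates to phloroglucinol carboxylates and the Claisen cyclisation of 3,5-dioxo esters; the pairing of an aryloxymalonate with a keto ester whose second nucleophilic carbon is only benzylic is not established. Each E ring closes by a 6-exo-trig Dieckmann-type acyl substitution. No stereocentre is formed. The selectivity required is carbon over oxygen acylation in the ring closure (the oxygen path would give a 4-hydroxy-2-pyranone): with excess base and ethoxide present the lactone can reopen while the aromatic polyphenolate is the most stable end point, and one equivalent of base per keto ester in the first stage keeps the malonate electrophilic. The aryl methyl ethers and diaryl ethers are inert to NaH, and identical ethyl esters on both partners prevent ester scrambling.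

Step 17
Reactants: 29 diethyl 3,3'-{[5-methoxy-2-(ArABC-oxy)-1,3-phenylene]bis(oxy)}bis[2,4,6-trihydroxy-5-(2,4,6-trimethoxyphenyl)benzoate]
Product: 31 3,3'-{[5-methoxy-2-(ArABC-oxy)-1,3-phenylene]bis(oxy)}bis(2',4',6'-trimethoxybiphenyl-2,4,6-triol), via dicarboxylic acid 30 (not isolated)
Conditions: 2 M KOH, EtOH/H2O (degassed), 90 °C, argon; then 2 M HCl, 60 °C
Reagents that add atoms: none
Why: Ester hydrolysis followed by decarboxylation, which is facile for 2,4,6-trihydroxybenzoic acids because ipso protonation gives a β-keto acid tautomer, should remove both E3 carboxyl groups.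

Step 18
Reactants: 31 3,3'-{[5-methoxy-2-(ArABC-oxy)-1,3-phenylene]bis(oxy)}bis(2',4',6'-trimethoxybiphenyl-2,4,6-triol)
Product: 32 CNP0117322.0
Conditions: BBr3 (40 equiv), CH2Cl2, −78 °C to rt; H2O, 0 °C
Reagents that add atoms: none
Why: BBr3 cleaves aryl methyl ethers through the O–B adduct and bromide attack at methyl while leaving diaryl ethers and biaryl bonds untouched, so all sixteen methoxy groups should fall to hydroxyls.

**Compound list**

1 | 1-(2,6-dihydroxy-4-methoxyphenyl)ethan-1-one | CC(=O)c1c(O)cc(OC)cc1O | starting material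
2 | 1-[2,6-bis(benzyloxy)-4-methoxyphenyl]ethan-1-one | CC(=O)c1c(OCc2ccccc2)cc(OC)cc1OCc1ccccc1 | intermediate
3 | 2,6-bis(benzyloxy)-4-methoxyphenyl acetate | CC(=O)Oc1c(OCc2ccccc2)cc(OC)cc1OCc1ccccc1 | intermediate
4 | 2,6-bis(benzyloxy)-4-methoxyphenol | Oc1c(OCc2ccccc2)cc(OC)cc1OCc1ccccc1 | intermediate
5 | 4-bromo-2,6-dimethoxyphenol | COc1cc(Br)cc(OC)c1O | starting material
6 | 5-bromo-1,3-dimethoxy-2-(methoxymethoxy)benzene | COCOc1c(OC)cc(Br)cc1OC | intermediate
7 | 1,3-bis(benzyloxy)-2-[3,5-dimethoxy-4-(methoxymethoxy)phenoxy]-5-methoxybenzene | COCOc1c(OC)cc(Oc2c(OCc3ccccc3)cc(OC)cc2OCc2ccccc2)cc1OC | intermediate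
8 | 4-[2,6-bis(benzyloxy)-4-methoxyphenoxy]-2,6-dimethoxyphenol | COc1cc(Oc2c(OCc3ccccc3)cc(OC)cc2OCc2ccccc2)cc(OC)c1O | intermediate
9 | 2,6-dimethoxyphenol | COc1cccc(OC)c1O | starting material
10 | 4-iodo-2,6-dimethoxyphenol | COc1cc(I)cc(OC)c1O | intermediate
11 | 4-iodo-2,6-dimethoxyphenyl acetate | COc1cc(I)cc(OC)c1OC(C)=O | intermediate
12 | 3-bromo-4-iodo-2,6-dimethoxyphenyl acetate | COc1cc(I)c(Br)c(OC)c1OC(C)=O | intermediate
13 | 3-bromo-4-iodo-2,6-dimethoxyphenol | COc1cc(I)c(Br)c(OC)c1O | intermediate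
14 | (3,5-dimethoxyphenyl)boronic acid | COc1cc(OC)cc(B(O)O)c1 | starting material
15 | 2-bromo-4-(3,5-dimethoxyphenoxy)-1-iodo-3,5-dimethoxybenzene | COc1cc(OC)cc(Oc2c(OC)cc(I)c(Br)c2OC)c1 | intermediate
16 | 1,3-bis(benzyloxy)-2-{4-[2-bromo-4-(3,5-dimethoxyphenoxy)-3,5-dimethoxyphenoxy]-3,5-dimethoxyphenoxy}-5-methoxybenzene | COc1cc(OC)cc(Oc2c(OC)cc(Oc3c(OC)cc(Oc4c(OCc5ccccc5)cc(OC)cc4OCc4ccccc4)cc3OC)c(Br)c2OC)c1 | intermediate
17 | (2,4,6-trimethoxyphenyl)boronic acid | COc1cc(OC)c(B(O)O)c(OC)c1 | starting material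
18 | 1,3-bis(benzyloxy)-5-methoxy-2-(ArABC-oxy)benzene | COc1cc(OC)cc(Oc2c(OC)cc(Oc3c(OC)cc(Oc4c(OCc5ccccc5)cc(OC)cc4OCc4ccccc4)cc3OC)c(-c3c(OC)cc(OC)cc3OC)c2OC)c1 | intermediate
19 | 5-methoxy-2-(ArABC-oxy)benzene-1,3-diol | COc1cc(OC)cc(Oc2c(OC)cc(Oc3c(OC)cc(Oc4c(O)cc(OC)cc4O)cc3OC)c(-c3c(OC)cc(OC)cc3OC)c2OC)c1 | intermediate
20 | diethyl bromomalonate | CCOC(=O)C(Br)C(=O)OCC | starting material
21 | tetraethyl 2,2'-{[5-methoxy-2-(ArABC-oxy)-1,3-phenylene]bis(oxy)}dimalonate (ring D bis(aryloxymalonate)) | COc1cc(OC)cc(Oc2c(OC)cc(Oc3c(OC)cc(Oc4c(OC(C(=O)OCC)C(=O)OCC)cc(OC)cc4OC(C(=O)OCC)C(=O)OCC)cc3OC)c(-c3c(OC)cc(OC)cc3OC)c2OC)c1 | intermediate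
22 | 2,4,6-trimethoxybenzaldehyde | COc1cc(OC)c(C=O)c(OC)c1 | starting material
23 | (methoxymethyl)triphenylphosphonium chloride | COC[P+](c1ccccc1)(c1ccccc1)c1ccccc1.[Cl-] | starting material
24 | 1,3,5-trimethoxy-2-(2-methoxyethenyl)benzene (E/Z mixture, both isomers used) | COC=Cc1c(OC)cc(OC)cc1OC | intermediate
25 | 2-(2,4,6-trimethoxyphenyl)acetaldehyde | O=CCc1c(OC)cc(OC)cc1OC | intermediate
26 | ethyl diazoacetate | CCOC(=O)C=[N+]=[N-] | starting material
27 | ethyl 3-oxo-4-(2,4,6-trimethoxyphenyl)butanoate | CCOC(=O)CC(=O)Cc1c(OC)cc(OC)cc1OC | intermediate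
28 | acyclic bis(Claisen adduct): each ring D oxygen carries CH(CO2Et)–CO–CH(CO2Et)–CO–CH2–(2,4,6-trimethoxyphenyl); enolisable centres, configuration not defined | COc1cc(OC)cc(Oc2c(OC)cc(Oc3c(OC)cc(Oc4c(OC(C(=O)OCC)C(=O)C(C(=O)OCC)C(=O)Cc5c(OC)cc(OC)cc5OC)cc(OC)cc4OC(C(=O)OCC)C(=O)C(C(=O)OCC)C(=O)Cc4c(OC)cc(OC)cc4OC)cc3OC)c(-c3c(OC)cc(OC)cc3OC)c2OC)c1 | intermediate
29 | diethyl 3,3'-{[5-methoxy-2-(ArABC-oxy)-1,3-phenylene]bis(oxy)}bis[2,4,6-trihydroxy-5-(2,4,6-trimethoxyphenyl)benzoate] | COc1cc(OC)cc(Oc2c(OC)cc(Oc3c(OC)cc(Oc4c(Oc5c(O)c(C(=O)OCC)c(O)c(-c6c(OC)cc(OC)cc6OC)c5O)cc(OC)cc4Oc4c(O)c(C(=O)OCC)c(O)c(-c5c(OC)cc(OC)cc5OC)c4O)cc3OC)c(-c3c(OC)cc(OC)cc3OC)c2OC)c1 | intermediate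
30 | 3,3'-{[5-methoxy-2-(ArABC-oxy)-1,3-phenylene]bis(oxy)}bis[2,4,6-trihydroxy-5-(2,4,6-trimethoxyphenyl)benzoic acid] | COc1cc(OC)cc(Oc2c(OC)cc(Oc3c(OC)cc(Oc4c(Oc5c(O)c(C(=O)O)c(O)c(-c6c(OC)cc(OC)cc6OC)c5O)cc(OC)cc4Oc4c(O)c(C(=O)O)c(O)c(-c5c(OC)cc(OC)cc5OC)c4O)cc3OC)c(-c3c(OC)cc(OC)cc3OC)c2OC)c1 | intermediate
31 | 3,3'-{[5-methoxy-2-(ArABC-oxy)-1,3-phenylene]bis(oxy)}bis(2',4',6'-trimethoxybiphenyl-2,4,6-triol) | COc1cc(OC)cc(Oc2c(OC)cc(Oc3c(OC)cc(Oc4c(Oc5c(O)cc(O)c(-c6c(OC)cc(OC)cc6OC)c5O)cc(OC)cc4Oc4c(O)cc(O)c(-c5c(OC)cc(OC)cc5OC)c4O)cc3OC)c(-c3c(OC)cc(OC)cc3OC)c2OC)c1 | intermediate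
32 | CNP0117322.0 | Oc1cc(O)cc(Oc2c(O)cc(Oc3c(O)cc(Oc4c(Oc5c(O)cc(O)c(-c6c(O)cc(O)cc6O)c5O)cc(O)cc4Oc4c(O)cc(O)c(-c5c(O)cc(O)cc5O)c4O)cc3O)c(-c3c(O)cc(O)cc3O)c2O)c1 | target

**Step count and risks**

Total steps: 18. Longest linear sequence: 11 steps (1, 2, 4, 5, 10, 11, 12, 13, 16, 17, 18; the branch from 9 through steps 6–9 is equally long).

Steps most likely to fail:

1. Step 16 (proposed new method). The ring-closing acylation at the weakly acidic benzylic carbon may stall, closure through oxygen may take over, or ethoxide may cleave the aryloxymalonate by retro-Claisen reaction before condensation. The fallback sets out from diol 19 and comes back to the route at target 32, bringing in the E–F units as finished arenes by known aryl ether chemistry. Commercial 1,3,5-trimethoxybenzene would be dimerised oxidatively (PhI(OCOCF3)2, BF3·OEt2, CH2Cl2, −78 °C) to 2,2',4,4',6,6'-hexamethoxybiphenyl F1. Mono-iodination (NIS, MeCN) would give 3-iodo-2,2',4,4',6,6'-hexamethoxybiphenyl F2. A twofold Ullmann etherification of 19 with F2 (CuI, picolinic acid, K3PO4, DMSO, 110 °C) would give the fully methylated octaaryl tetraether F3, which the BBr3 conditions of step 18 (here twenty-two methyl ethers) should convert into 32.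

2. Step 11. Protodeboronation of the 2,6-dialkoxyarylboronic acid may outrun transmetalation at the doubly flanked bromide, or oxidative addition may stall. The fallback sets out from 16 and comes back at 18 and gives up boron altogether. 1,3,5-Trimethoxybenzene would be lithiated (n-BuLi, THF, 0 °C) and transmetalated with ZnCl2 to (2,4,6-trimethoxyphenyl)zinc chloride F4, which would be joined to 16 by Negishi coupling (Pd2(dba)3, RuPhos, THF, 70 °C). This is an anhydrous, base-free transmetalation with a preformed organozinc, so the protodeboronation path no longer exists.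

3. Step 13. Halogen transfer from the bromomalonate to the very electron-rich ring D, C-alkylation at D3/D5 in place of O-alkylation, or incomplete second alkylation may occur. The fallback sets out from 19 and comes back at 21. Both O–H bonds would be functionalised by Rh2(OAc)4-catalysed carbenoid O–H insertion of diethyl diazomalonate (2.5 equiv, CH2Cl2, reflux), under neutral conditions with neither base nor an electrophilic halogen. It makes no new compound (F0).

Further compounds
F1 | step 16 | 2,2',4,4',6,6'-hexamethoxybiphenyl | COc1cc(OC)c(-c2c(OC)cc(OC)cc2OC)c(OC)c1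
F2 | step 16 | 3-iodo-2,2',4,4',6,6'-hexamethoxybiphenyl | COc1cc(OC)c(-c2c(OC)cc(OC)c(I)c2OC)c(OC)c1
F3 | step 16 | fully O-methylated target skeleton (5-methoxy-2-(ArABC-oxy)-1,3-phenylene bis(ether) of two 2,2',4,4',6,6'-hexamethoxybiphenyl-3-ols) | COc1cc(OC)cc(Oc2c(OC)cc(Oc3c(OC)cc(Oc4c(Oc5c(OC)cc(OC)c(-c6c(OC)cc(OC)cc6OC)c5OC)cc(OC)cc4Oc4c(OC)cc(OC)c(-c5c(OC)cc(OC)cc5OC)c4OC)cc3OC)c(-c3c(OC)cc(OC)cc3OC)c2OC)c1
F4 | step 11 | (2,4,6-trimethoxyphenyl)zinc chloride | COc1cc(OC)c([Zn]Cl)c(OC)c1
F0 | step 13 | none | none
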